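Abbreviations: TBS = tert-butyldimethylsilyl, TBSO = TBS ether oxygen, Tf = trifluoromethanesulfonyl. Lactone numbering: O1, C2(=O), C3, C4, C5; C6 is the exocyclic CH on C3 (ring A), C7 the CH2 on C4 (ring B).

## Structural features

The target is a γ-butyrolactone carrying ring A (3,4-dihydroxy-5-methoxyphenyl) on the exocyclic carbon C6, doubly bonded to C3, and ring B (4-hydroxy-3-methoxyphenyl) joined to C4 through the methylene C7. There is one stereocentre, C4 (S), with no neighbouring stereocentre to relay from, and one stereogenic alkene, C3=C6 (Z), which places ring A on the side of the lactone carbonyl; this is not the isomer that an aldol condensation and dehydration on a lactone delivers. The fragile elements are the free catechol of ring A (oxidised in air under base), the arylidene lactone (a Michael acceptor whose Z geometry can be lost through light, radicals, iodine or reversible addition of nucleophiles) and the lactone itself. C4–H is allylic but cross-conjugated with the carbonyl, so mild base should not remove it. The real difficulty is to create the isolated C4 stereocentre and the Z alkene under independent control and to keep both while ring B is attached. The feature the key step uses is that C4 bears two methylene arms, C5 (bound to O1) and C7 (bound to ring B): if C7 also carries oxygen, then C4, C5, C7 and that oxygen form a 3-substituted oxetane with C4 prochiral, and the C2 carboxyl group on C3 can open one arm to make C5–O1. The same feature means that in the hydroxymethyl lactone the two arms differ only in which oxygen is acylated, which matters for how that intermediate is handled.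

## Logic of the disconnections

17 ⇒ 16. Three phenolic O–Si bonds are cut. All phenols are masked with one group so that a single buffered fluoride step ends the route. The forward step must avoid phenoxide formation, which would endanger the catechol and the Z alkene.

16 ⇒ 11 + 15 (15 from 14, from 13, from 12). The C7–aryl bond of ring B is cut, giving an sp3 electrophile at C7 and an aryl nucleophile. This removes a whole aryl unit and leaves the stereocentre and the alkene untouched. The forward step must be a two-electron substitution, fast at low temperature, because a radical at C7 is homoallylic to C3=C6 and could add reversibly to C3 and scramble the geometry. It must also beat conjugate addition at C6.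

11 ⇒ 10. The C7–O sulfonate bond is a functional group change only. It turns the hydroxyl released by the key step into the best leaving group for a polar displacement and removes the free hydroxyl that could take part in acyl transfer. The forward step must be cold and quick.

10 ⇒ 9. The C5–O1 bond is cut, opening the lactone ring and re-forming the oxetane from C5, C4, C7 and the C7 oxygen. The stereocentre disappears and an achiral acid remains. The forward step must distinguish two enantiotopic CH2 groups and outrun unselective self-opening.

9 ⇒ 6 (through 8 and 7). The C2–C3 bond is cut: the carboxyl carbon is added last, by carboxylation of an alkenyl anion, so that acid and oxetane coexist only briefly. The forward step must retain the alkene geometry and release the acid under cold, mild conditions.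

6 ⇒ 3 + 5 (5 from 4). The C3–C4 bond is cut between an alkenyl dibromide and the oxetanyl nucleophile. The gain is that the alkene geometry is reduced to a question of which C–Br bond reacts first. The forward step must couple only the bromide trans to ring A and stop after one coupling.

3 ⇒ 2 ⇒ 1. The C3=C6 bond is cut to an aldehyde and a one-carbon dibromomethylene unit; two O–Si bonds lead back to commercial 1, which already has the full oxygen pattern of ring A. The forward steps are routine.

13 ⇒ 12. One O–Si bond; the phenol of ring B must be masked before metalation.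

## Other disconnections considered

Alternative 1: The cut runs through ring A itself (C1'–C2' and C5'–C6'), so ring A is assembled last. Forward, the 2-stannyl diene A3, which already contains the lactone, C4 and the Z alkene, would be coupled with the 4-chlorocyclobutenone A2 (derived from diisopropyl squarate A1) under Pd2(dba)3 (dba = dibenzylideneacetone) and tri(2-furyl)phosphine. On warming, the dienylcyclobutenone would open to a dienylketene, which closes and tautomerises to the C5' phenol A4.
- In its favour: the three oxygens of ring A arrive fully differentiated (C5' free, C3' and C4' as isopropyl ethers), and the pericyclic cascade needs no catalyst control. For late variation of ring A it would be the better plan.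
- Against it here: ring A is available intact as 1, so building it gains nothing. The cut leaves C4 and the Z alkene unsolved and moves them into the synthesis of A3. The Z geometry must survive a thermal step, and O-methylation, removal of two isopropyl ethers and a silyl ether still follow, with tin waste.
- Comparison: equal in regiochemical security for ring A and mechanistically more robust in the ring-forming event, but clearly longer, and it does not address the stereocentre.

Alternative 2: The cut is at O1 (C2–O1 and C5–O1 formed by oxygen insertion), leading to the prochiral 3-benzylcyclobutanone A5 with ring B in place. Forward, Baeyer–Villiger oxidation with cyclohexanone monooxygenase and O2, or aqueous H2O2 with a chiral phosphoric acid, would give lactone A6, with C4 set by which enantiotopic ring CH2 migrates.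
- In its favour: this desymmetrisation is established for exactly this substrate class, which is better precedent than the chosen key step has. Ring B is present before the stereocentre is made, so no sp3–sp2 coupling next to a Michael acceptor is needed. A6 has no free hydroxymethyl arm and so no acyl-transfer route to racemisation. On these three points it is the better plan.
- Against it: A6 lacks C6 and ring A. Aldol addition to 2 and dehydration would give mainly the E arylidene lactone A7, and the Z isomer 16 would then need a photoisomerisation that stops at a photostationary mixture and requires separation.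
- Comparison: step counts are about equal (A5 needs a ketene cycloaddition to a protected allylarene and a dechlorination). The alternative is stronger at C4 and weaker at C3=C6, whereas the chosen plan fixes the geometry before the stereocentre exists.

Alternative 3: The cut is the C3–C4 bond, opening the lactone to the ester A8 of a silyl-protected coniferyl alcohol with the arylpropiolic acid of ring A. Forward, A8 would take up H2 over Rh(cod)2OTf (cod = cycloocta-1,5-diene) and one enantiomer of BINAP (2,2'-bis(diphenylphosphino)-1,1'-binaphthyl). Oxidative cyclisation on monovalent rhodium would give a rhodacyclopentene (C3–C4 formed), and hydrogenolysis of the two Rh–C bonds would place hydrogen on C6 and C7, giving A9, identical with 16.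
- In its favour: one step would create the ring, the C4 stereocentre, the C7 methylene and the Z geometry, since C4 and hydrogen add to the same face of the alkyne. The whole route would be about six steps, with no substitution at C7 and no hydroxymethyl intermediate. In convergence and step economy it is clearly the better plan, and in control of alkene geometry it is the equal.
- Against it: ester tethers prefer the s-trans conformer, which holds alkyne and alkene apart, and the alkene is a 1,2-disubstituted styrene. Both slow the cyclisation relative to plain hydrogenation. The cinnamyl-type C5–O1 bond can ionise or be hydrogenolysed, and enantioselection with this tether is hard to foresee.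
- Comparison: the chosen plan is longer but separates geometry, stereocentre and ring B into steps that can be optimised independently; the alternative is a single all-or-nothing step.

Key step: step 5

Assumptions and remarks on the chemistry:
- The enantiomer of the phosphoric acid that gives the 4R alcohol 10 cannot be assigned in advance for this substrate. The R catalyst is written; its mirror image is used if the sense of induction is the opposite.
- The C4 descriptor is R in 10 and S from 11 onward. This reflects a change of CIP priorities at C7 only; no bond at C4 is touched after step 5.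
- Acid 9 is never stored or concentrated, because carboxylic acids that carry an oxetane isomerise to lactones on standing or warming. Its storable form is the lithium salt 8.
- Light is excluded from compound 6 onward.

## Route

Step 1
Reactants: 1 3,4-dihydroxy-5-methoxybenzaldehyde
Product: 2 3,4-bis(TBSO)-5-methoxybenzaldehyde
Conditions: TBSCl (2.5 equiv), imidazole (5 equiv), DMF, 23 °C
Reagents that add atoms: tert-butyldimethylsilyl chloride, C[Si](C)(Cl)C(C)(C)C
Why: Imidazole-promoted O-silylation of both phenols; aryl TBS ethers should tolerate the organozinc, the organolithium at −78 °C, the Brønsted acid and the cuprate, and all come off together at the end.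

Step 2
Reactants: 2 3,4-bis(TBSO)-5-methoxybenzaldehyde
Product: 3 1,2-bis(TBSO)-5-(2,2-dibromoethenyl)-3-methoxybenzene
Conditions: CBr4, PPh3, Zn dust, CH2Cl2, 23 °C; then 2, 0 → 23 °C
Reagents that add atoms: carbon tetrabromide, BrC(Br)(Br)Br
Why: Ramirez dibromo-olefination (first stage of the Corey–Fuchs sequence), a Wittig reaction of Ph3P=CBr2; zinc consumes the bromine that would otherwise give Ph3PBr2, so no brominating phosphorane is left to attack the silyl ethers.

Step 3
Reactants: 3 1,2-bis(TBSO)-5-(2,2-dibromoethenyl)-3-methoxybenzene; 4 3-iodooxetane
Product: 6 3-[(1Z)-1-bromo-2-(3,4-bis(TBSO)-5-methoxyphenyl)ethenyl]oxetane (bromine cis to ring A), via oxetan-3-ylzinc iodide 5 (not isolated)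
Conditions: 4, Zn dust (activated with BrCH2CH2Br and Me3SiCl), LiCl, THF, 25 °C; then 3, PdCl2(DPEphos) (5 mol%) [DPEphos = bis(2-diphenylphosphinophenyl) ether], THF, 0 → 23 °C
Reagents that add atoms: zinc, [Zn] (kept only in intermediate 5)
Why: Trans-selective Negishi mono-coupling of a 1,1-dibromoalkene: zerovalent palladium should insert into the less hindered C–Br bond trans to ring A, so the oxetanyl group enters trans and the remaining bromide stays cis to ring A. The second C–Br bond is then flanked by ring A and the oxetane and should react much more slowly; the oxetan-3-yl group is a well-behaved secondary alkyl because β-hydride elimination would have to form a strained oxete.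

Step 4
Reactants: 6 3-[(1Z)-1-bromo-2-(3,4-bis(TBSO)-5-methoxyphenyl)ethenyl]oxetane
Product: 9 (2Z)-3-(3,4-bis(TBSO)-5-methoxyphenyl)-2-(oxetan-3-yl)prop-2-enoic acid (ring A cis to the carboxyl group), via alkenyllithium 7 (not isolated), via lithium carboxylate 8 (not isolated)
Conditions: t-BuLi (2.0 equiv), THF, −78 °C; CO2 (g), −78 → −20 °C; extraction of 8 into cold water; then cold aq. NaHSO4 (pH 3–4)/PhMe, 0 °C; PhMe solution dried cold and used at once
Reagents that add atoms: carbon dioxide, O=C=O; tert-butyllithium, [Li]C(C)(C)C (lithium kept only in intermediates 7 and 8)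
Why: Bromine–lithium exchange is much faster than any deprotonation at −78 °C, and an α-alkyl, β-aryl alkenyllithium is configurationally stable at that temperature, so carboxylation should proceed with retention. Exactly two equivalents of t-BuLi avoid pivalate, and the acid is freed from its stable salt only in the cold and carried on in toluene without concentration.

Step 5
Reactants: 9 (2Z)-3-(3,4-bis(TBSO)-5-methoxyphenyl)-2-(oxetan-3-yl)prop-2-enoic acid
Product: 10 (3Z,4R)-3-[(3,4-bis(TBSO)-5-methoxyphenyl)methylidene]-4-(hydroxymethyl)oxolan-2-one
Conditions: (R)-TRIP [(R)-3,3'-bis(2,4,6-triisopropylphenyl)-1,1'-binaphthyl-2,2'-diyl hydrogen phosphate] (10 mol%), PhMe (0.02 M), −20 °C, dark; cold filtration through a short silica pad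
Reagents that add atoms: none
Why: The phosphoric acid is expected to act bifunctionally: its P–OH group hydrogen-bonds to the oxetane oxygen and its P=O group accepts the carboxyl proton, so that a carboxyl oxygen attacks one oxetane CH2 from the side opposite the breaking C–O bond while the strain of the four-membered ring is released. The closest known reaction type is the catalytic enantioselective intramolecular opening of 3-substituted oxetanes by a tethered hydroxyl group to give five-membered cyclic ethers; that a carboxyl group is a competent internal nucleophile follows from the known thermal isomerisation of oxetane carboxylic acids to hydroxymethyl lactones. The lactone ring closes in the 5-exo-tet mode (O1 onto C5, the breaking C5–O bond lying outside the new ring); the attacked CH2 becomes C5 and the other is released as C7H2OH. C4, the former prochiral oxetane carbon, is the only new stereocentre and is controlled by the catalyst alone: the 2,4,6-triisopropylphenyl walls of the pocket decide which of the two enantiotopic CH2 groups lies under the bound carboxyl group. The step needs enantiotopic-group selectivity and a catalysed rate well above that of unselective self-opening; the substrate helps because the Z geometry turns the small vinylic hydrogen, not ring A, toward the oxetane, which can therefore rotate into the reactive conformer next to the carboxyl group on the same sp2 carbon. High dilution in toluene at −20 °C disfavours the bimolecular pathway in which one substrate acid activates the oxetane of another. The C3=C6 geometry is not involved and should be carried through unchanged.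

Step 6
Reactants: 10 (3Z,4R)-3-[(3,4-bis(TBSO)-5-methoxyphenyl)methylidene]-4-(hydroxymethyl)oxolan-2-one
Product: 11 [(3S,4Z)-4-[(3,4-bis(TBSO)-5-methoxyphenyl)methylidene]-5-oxooxolan-3-yl]methyl trifluoromethanesulfonate
Conditions: Tf2O, 2,6-lutidine, CH2Cl2, −78 °C; cold aqueous work-up, used crude at once
Reagents that add atoms: trifluoromethanesulfonic anhydride, O=S(=O)(OS(=O)(=O)C(F)(F)F)C(F)(F)F
Why: O-Sulfonylation of a primary alcohol with a hindered base should be complete within minutes at −78 °C and removes the free C7 hydroxyl, closing the acyl-transfer path from O1 to the C7 oxygen that would interconvert the enantiomers. A triflate is preferred to an iodide because its displacement is a two-electron SN2 process at −78 °C, whereas an iodide can react by electron transfer and a C7 radical could add reversibly to C3 and scramble the alkene geometry.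

Step 7
Reactants: 12 4-bromo-2-methoxyphenol
Product: 13 (4-bromo-2-methoxyphenoxy)(tert-butyl)dimethylsilane
Conditions: TBSCl, imidazole, DMF, 23 °C
Reagents that add atoms: tert-butyldimethylsilyl chloride, C[Si](C)(Cl)C(C)(C)C
Why: Imidazole-promoted O-silylation; the phenol must be masked before bromine–lithium exchange, and the same group as on ring A allows one final deprotection.

Step 8
Reactants: 11 [(3S,4Z)-4-[(3,4-bis(TBSO)-5-methoxyphenyl)methylidene]-5-oxooxolan-3-yl]methyl trifluoromethanesulfonate; 13 (4-bromo-2-methoxyphenoxy)(tert-butyl)dimethylsilane
Product: 16 (3Z,4S)-3-[(3,4-bis(TBSO)-5-methoxyphenyl)methylidene]-4-[(4-(TBSO)-3-methoxyphenyl)methyl]oxolan-2-one, via aryllithium 14 (not isolated), via lithium diarylcuprate 15 (not isolated)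
Conditions: 13, t-BuLi (2 equiv per 13), Et2O, −78 °C; CuBr·SMe2 (0.5 equiv per aryllithium), −78 → −30 °C; then 11 (limiting; 1.5 equiv of 15), Et2O, −78 °C; aq. NH4Cl
Reagents that add atoms: tert-butyllithium, [Li]C(C)(C)C (lithium only in intermediates 14 and 15); copper bromide–dimethyl sulfide complex, [Cu]Br.CSC (copper only in intermediate 15)
Why: SN2 displacement of a primary triflate by a lithium diarylcuprate should be fast at −78 °C, where conjugate addition to the α-substituted, electron-rich arylidene lactone and attack at the lactone carbonyl are not expected to compete. An iodide-free copper source and ether (not THF) are chosen so that the triflate is not diverted to the iodide or into solvent ring-opening; C4 is not involved, so its configuration should be retained.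

Step 9
Reactants: 16 (3Z,4S)-3-[(3,4-bis(TBSO)-5-methoxyphenyl)methylidene]-4-[(4-(TBSO)-3-methoxyphenyl)methyl]oxolan-2-one
Product: 17 (3Z,4S)-3-[(3,4-dihydroxy-5-methoxyphenyl)methylidene]-4-[(4-hydroxy-3-methoxyphenyl)methyl]oxolan-2-one
Conditions: Bu4NF, AcOH (1:1, 3.6 equiv), THF, 0 °C, Ar, dark
Reagents that add atoms: none
Why: Fluoride cleavage of three aryl silyl ethers; acetic acid keeps the liberated phenols protonated, so no phenoxide is present to weaken the C3=C6 double bond by push–pull conjugation (Z to E drift) or to let the catechol oxidise.

## Compound list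

1 | 3,4-dihydroxy-5-methoxybenzaldehyde | COc1cc(C=O)cc(O)c1O | starting material
2 | 3,4-bis(TBSO)-5-methoxybenzaldehyde | O=Cc1cc(O[Si](C)(C)C(C)(C)C)c(O[Si](C)(C)C(C)(C)C)c(OC)c1 | intermediate
3 | 1,2-bis(TBSO)-5-(2,2-dibromoethenyl)-3-methoxybenzene | BrC(Br)=Cc1cc(O[Si](C)(C)C(C)(C)C)c(O[Si](C)(C)C(C)(C)C)c(OC)c1 | intermediate
4 | 3-iodooxetane | IC1COC1 | starting material
5 | oxetan-3-ylzinc iodide | I[Zn]C1COC1 | intermediate (not isolated)
6 | 3-[(1Z)-1-bromo-2-(3,4-bis(TBSO)-5-methoxyphenyl)ethenyl]oxetane, bromine cis to ring A | Br/C(=C\c1cc(O[Si](C)(C)C(C)(C)C)c(O[Si](C)(C)C(C)(C)C)c(OC)c1)C1COC1 | intermediate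
7 | 2-(3,4-bis(TBSO)-5-methoxyphenyl)-1-(oxetan-3-yl)ethenyllithium, lithium cis to ring A | [Li]/C(=C\c1cc(O[Si](C)(C)C(C)(C)C)c(O[Si](C)(C)C(C)(C)C)c(OC)c1)C1COC1 | intermediate (not isolated)
8 | lithium (2Z)-3-(3,4-bis(TBSO)-5-methoxyphenyl)-2-(oxetan-3-yl)prop-2-enoate | [Li+].[O-]C(=O)/C(=C\c1cc(O[Si](C)(C)C(C)(C)C)c(O[Si](C)(C)C(C)(C)C)c(OC)c1)C1COC1 | intermediate (not isolated)
9 | (2Z)-3-(3,4-bis(TBSO)-5-methoxyphenyl)-2-(oxetan-3-yl)prop-2-enoic acid | OC(=O)/C(=C\c1cc(O[Si](C)(C)C(C)(C)C)c(O[Si](C)(C)C(C)(C)C)c(OC)c1)C1COC1 | intermediate
10 | (3Z,4R)-3-[(3,4-bis(TBSO)-5-methoxyphenyl)methylidene]-4-(hydroxymethyl)oxolan-2-one | OC[C@@H]1COC(=O)/C1=C\c1cc(O[Si](C)(C)C(C)(C)C)c(O[Si](C)(C)C(C)(C)C)c(OC)c1 | intermediate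
11 | [(3S,4Z)-4-[(3,4-bis(TBSO)-5-methoxyphenyl)methylidene]-5-oxooxolan-3-yl]methyl trifluoromethanesulfonate | FC(F)(F)S(=O)(=O)OC[C@@H]1COC(=O)/C1=C\c1cc(O[Si](C)(C)C(C)(C)C)c(O[Si](C)(C)C(C)(C)C)c(OC)c1 | intermediate
12 | 4-bromo-2-methoxyphenol | COc1cc(Br)ccc1O | starting material
13 | (4-bromo-2-methoxyphenoxy)(tert-butyl)dimethylsilane | COc1cc(Br)ccc1O[Si](C)(C)C(C)(C)C | intermediate
14 | [4-(TBSO)-3-methoxyphenyl]lithium | COc1cc([Li])ccc1O[Si](C)(C)C(C)(C)C | intermediate (not isolated)
15 | lithium bis[4-(TBSO)-3-methoxyphenyl]cuprate | [Li+].COc1cc([Cu-]c2ccc(O[Si](C)(C)C(C)(C)C)c(OC)c2)ccc1O[Si](C)(C)C(C)(C)C | intermediate (not isolated)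
16 | (3Z,4S)-3-[(3,4-bis(TBSO)-5-methoxyphenyl)methylidene]-4-[(4-(TBSO)-3-methoxyphenyl)methyl]oxolan-2-one | COc1cc(C[C@@H]2COC(=O)/C2=C\c2cc(O[Si](C)(C)C(C)(C)C)c(O[Si](C)(C)C(C)(C)C)c(OC)c2)ccc1O[Si](C)(C)C(C)(C)C | intermediate
17 | (3Z,4S)-3-[(3,4-dihydroxy-5-methoxyphenyl)methylidene]-4-[(4-hydroxy-3-methoxyphenyl)methyl]oxolan-2-one | COc1cc(C[C@@H]2COC(=O)/C2=C\c2cc(O)c(O)c(OC)c2)ccc1O | target

## Step count and risk

Total step count: 9. Longest linear sequence: 8 (steps 1–6, 8 and 9, from 1 to 17); step 7 is a one-step branch.

Least certain steps:

Step 5 (key step).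
- What may go wrong: insufficient discrimination between the two enantiotopic CH2 groups. The short, planar acrylic acid tether cannot place the attacking oxygen fully anti to the breaking C–O bond, so the catalysed path may be slow enough for unselective self-opening to compete. Enantiomeric purity could also erode by acyl transfer from O1 to the free C7 hydroxyl (through a bicyclic tetrahedral intermediate) if 10 is exposed for long to acid, base or silica; hence the cold, short work-up and immediate triflation.
- Fallback (resolution instead of desymmetrisation), from 9 back to 10: the acid is isomerised without stereocontrol (catalytic diphenyl phosphate, PhMe, 60 °C) to the racemic hydroxymethyl lactone F1. F1 is then resolved by lipase-catalysed acylation (Burkholderia cepacia lipase, vinyl acetate, t-BuOMe, 23 °C), with an enzyme selected to acylate the 4S alcohol to the acetate F2. Unreacted 10 is separated and enters step 6.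

Step 8.
- What may go wrong: competing conjugate addition of the cuprate at C6, attack at the lactone carbonyl, or elimination of triflic acid toward a 4-methylene diene, if displacement at the β-branched C7 is slower than expected.
- Fallback (palladium cross-coupling with a mild arylzinc instead of cuprate substitution), from 10 back to 16: the alcohol is converted with CBr4 and PPh3 (CH2Cl2, 0 °C) into the (3Z,4S)-bromomethyl lactone F3. Aryllithium 14 is transmetalated with ZnCl2 to the arylzinc chloride F4. F3 and F4 are joined by a Negishi coupling of an unactivated primary alkyl bromide (Pd2(dba)3, P(c-C5H9)3, N-methylimidazole, THF/N-methylpyrrolidone, 80 °C), in which oxidative addition is an SN2 process, to give 16.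

Step 3.
- What may go wrong: loss of site selectivity between the two C–Br bonds, or double alkylation. Transmetalation of a secondary alkylzinc is slower than that of the primary reagents for which trans-selective mono-coupling is established, which gives the catalyst time to attack the second bromide or to isomerise 6.
- Fallback (geometry set by syn-hydrometalation of an alkyne instead of site-selective oxidative addition), from 3 back to 8:
  - n-BuLi (2 equiv, THF, −78 °C) converts 3 by exchange and Fritsch–Buttenberg–Wiechell rearrangement into the lithium arylacetylide F5, which is trapped with methyl chloroformate as the methyl arylpropiolate F6.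
  - Syn-hydrostannation (Bu3SnH, Pd(PPh3)4, THF) should give the α-stannyl ester F7, with tin on C3 and ring A cis to the ester.
  - Iododestannylation (I2, CH2Cl2, 0 °C) gives the α-iodo ester F8 with retention.
  - Negishi coupling of F8 with 5 (PdCl2(DPEphos), THF) gives the methyl ester F9.
  - LiOH (THF/H2O) gives 8, which is acidified as in step 4.

Step 4.
- What may go wrong: premature, unselective lactonisation while 9 is freed and transferred, since acid and oxetane sit in one molecule; or partial protonation or geometric isomerisation of the alkenyllithium.
- Fallback (palladium carbonylation instead of an organolithium), from 6 back to 8: ethoxycarbonylation (CO 1 atm, EtOH, Et3N, Pd(OAc)2, 1,1'-bis(diphenylphosphino)ferrocene, DMF, 70 °C) gives the ethyl ester F10 with retention. LiOH (THF/H2O, 23 °C) gives the salt 8, which can be purified and stored, with 9 released in portions immediately before step 5.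

## Further compounds

F1 | step 5 | racemic (3Z)-3-[(3,4-bis(TBSO)-5-methoxyphenyl)methylidene]-4-(hydroxymethyl)oxolan-2-one | OCC1COC(=O)/C1=C\c1cc(O[Si](C)(C)C(C)(C)C)c(O[Si](C)(C)C(C)(C)C)c(OC)c1
F2 | step 5 | [(3S,4Z)-4-[(3,4-bis(TBSO)-5-methoxyphenyl)methylidene]-5-oxooxolan-3-yl]methyl acetate (acetate of the enantiomer of 10) | CC(=O)OC[C@H]1COC(=O)/C1=C\c1cc(O[Si](C)(C)C(C)(C)C)c(O[Si](C)(C)C(C)(C)C)c(OC)c1
F3 | step 8 | (3Z,4S)-4-(bromomethyl)-3-[(3,4-bis(TBSO)-5-methoxyphenyl)methylidene]oxolan-2-one | BrC[C@@H]1COC(=O)/C1=C\c1cc(O[Si](C)(C)C(C)(C)C)c(O[Si](C)(C)C(C)(C)C)c(OC)c1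
F4 | step 8 | [4-(TBSO)-3-methoxyphenyl]zinc chloride | COc1cc([Zn]Cl)ccc1O[Si](C)(C)C(C)(C)C
F5 | step 3 | lithium (3,4-bis(TBSO)-5-methoxyphenyl)acetylide | [Li]C#Cc1cc(O[Si](C)(C)C(C)(C)C)c(O[Si](C)(C)C(C)(C)C)c(OC)c1
F6 | step 3 | methyl 3-(3,4-bis(TBSO)-5-methoxyphenyl)prop-2-ynoate | COC(=O)C#Cc1cc(O[Si](C)(C)C(C)(C)C)c(O[Si](C)(C)C(C)(C)C)c(OC)c1
F7 | step 3 | methyl (2E)-3-(3,4-bis(TBSO)-5-methoxyphenyl)-2-(tributylstannyl)prop-2-enoate (ring A cis to the ester) | COC(=O)/C(=C\c1cc(O[Si](C)(C)C(C)(C)C)c(O[Si](C)(C)C(C)(C)C)c(OC)c1)[Sn](CCCC)(CCCC)CCCC
F8 | step 3 | methyl (2E)-3-(3,4-bis(TBSO)-5-methoxyphenyl)-2-iodoprop-2-enoate (ring A cis to the ester) | COC(=O)/C(I)=C\c1cc(O[Si](C)(C)C(C)(C)C)c(O[Si](C)(C)C(C)(C)C)c(OC)c1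
F9 | step 3 | methyl (2Z)-3-(3,4-bis(TBSO)-5-methoxyphenyl)-2-(oxetan-3-yl)prop-2-enoate | COC(=O)/C(=C\c1cc(O[Si](C)(C)C(C)(C)C)c(O[Si](C)(C)C(C)(C)C)c(OC)c1)C1COC1
F10 | step 4 | ethyl (2Z)-3-(3,4-bis(TBSO)-5-methoxyphenyl)-2-(oxetan-3-yl)prop-2-enoate | CCOC(=O)/C(=C\c1cc(O[Si](C)(C)C(C)(C)C)c(O[Si](C)(C)C(C)(C)C)c(OC)c1)C1COC1
A1 | alternative 1 | diisopropyl squarate (3,4-diisopropoxycyclobut-3-ene-1,2-dione) | CC(C)OC1=C(OC(C)C)C(=O)C1=O
A2 | alternative 1 | 4-chloro-2,3-diisopropoxycyclobut-2-en-1-one | CC(C)OC1=C(OC(C)C)C(Cl)C1=O
A3 | alternative 1 | (3Z,4S)-4-[(4-(TBSO)-3-methoxyphenyl)methyl]-3-[2-(tributylstannyl)prop-2-en-1-ylidene]oxolan-2-one | COc1cc(C[C@@H]2COC(=O)/C2=C\C(=C)[Sn](CCCC)(CCCC)CCCC)ccc1O[Si](C)(C)C(C)(C)C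
A4 | alternative 1 | (3Z,4S)-3-[(3-hydroxy-4,5-diisopropoxyphenyl)methylidene]-4-[(4-(TBSO)-3-methoxyphenyl)methyl]oxolan-2-one (C5' phenol) | COc1cc(C[C@@H]2COC(=O)/C2=C\c2cc(O)c(OC(C)C)c(OC(C)C)c2)ccc1O[Si](C)(C)C(C)(C)C
A5 | alternative 2 | 3-[(4-(TBSO)-3-methoxyphenyl)methyl]cyclobutan-1-one | COc1cc(CC2CC(=O)C2)ccc1O[Si](C)(C)C(C)(C)C
A6 | alternative 2 | (4S)-4-[(4-(TBSO)-3-methoxyphenyl)methyl]oxolan-2-one | COc1cc(C[C@@H]2COC(=O)C2)ccc1O[Si](C)(C)C(C)(C)C
A7 | alternative 2 | (3E,4S)-3-[(3,4-bis(TBSO)-5-methoxyphenyl)methylidene]-4-[(4-(TBSO)-3-methoxyphenyl)methyl]oxolan-2-one | COc1cc(C[C@@H]2COC(=O)/C2=C/c2cc(O[Si](C)(C)C(C)(C)C)c(O[Si](C)(C)C(C)(C)C)c(OC)c2)ccc1O[Si](C)(C)C(C)(C)C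
A8 | alternative 3 | (2E)-3-[4-(TBSO)-3-methoxyphenyl]prop-2-en-1-yl 3-(3,4-bis(TBSO)-5-methoxyphenyl)prop-2-ynoate | COc1cc(/C=C/COC(=O)C#Cc2cc(O[Si](C)(C)C(C)(C)C)c(O[Si](C)(C)C(C)(C)C)c(OC)c2)ccc1O[Si](C)(C)C(C)(C)C
A9 | alternative 3 | (3Z,4S)-3-[(3,4-bis(TBSO)-5-methoxyphenyl)methylidene]-4-[(4-(TBSO)-3-methoxyphenyl)methyl]oxolan-2-one (identical with 16) | COc1cc(C[C@@H]2COC(=O)/C2=C\c2cc(O[Si](C)(C)C(C)(C)C)c(O[Si](C)(C)C(C)(C)C)c(OC)c2)ccc1O[Si](C)(C)C(C)(C)C
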